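The impurity in the flask amounts to 15.0% of its catalyst charge. That fraction, the lost share, meaning the part of the catalyst charge that the impurity can take one for one, is the quantity to watch at this bench.

| flask | substrate | reagent | free catalyst | impurity | remark |
|---|---|---|---|---|---|
| west | 0.20 mM | 1.1 equiv | 0.1 mol% | 0.042 µM | run made earlier |
| south-east | 0.20 mM | 1.1 equiv | 0.1 mol% | 0.066 µM | run made earlier |
| flask | 0.20 mM | 1.10 equiv | 0.1 mol% | 0.030 µM |  |

| run | time / min | product / % | substrate / % |
|---|---|---|---|
| west | 0.417 | 5.1 | 94.7 |
| west | 0.833 | 8.7 | 90.8 |
| west | 1.33 | 12.2 | 88.0 |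
| west | 1.50 | 12.7 | 87.2 |
| west | 2.00 | 16.6 | 83.5 |
| west | 2.50 | 18.8 | 81.1 |
| west | 3.00 | 22.0 | 77.8 |
| south-east | 0.417 | 4.6 | 96.1 |
| south-east | 0.833 | 7.2 | 93.3 |
| south-east | 1.33 | 10.4 | 89.7 |
| south-east | 1.50 | 11.4 | 88.2 |
| south-east | 2.00 | 14.5 | 85.8 |
| south-east | 2.50 | 16.4 | 83.1 |
| south-east | 3.00 | 19.0 | 80.1 |

(readings scatter by 0.3 percentage points)

- no earlier run changes the charge of free catalyst; that part of a forecast is a guess
- no earlier run changes the charge of reagent; that part of a forecast is a guess

- apparent order in reagent when 10% of the substrate are converted (percent change of the rate of making product for one percent more reagent charged)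
- factor on the rate of making product when 10% of the substrate are converted if free catalyst is charged twice over

The lost share was 21.0% in the west run and 33.0% in the south-east run, so their working catalyst stood in the ratio 1.18. Their product at the last reading gives a ratio of 1.16, read within the scatter, and the west run made more product than the south-east run. Scaling the west run by working catalyst, this reckoning expects about 23.7% product in the flask after 3.00 min. It gives 2.18 for a doubled catalyst charge and takes no stand on reagent, which was never varied. No further impurity should reach the flask, since the south-east run, with its larger lost share, made less product than the west run.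

The forecast says 0.9 for reagent, an order it calls a guess, and 2.2 for doubling, on the ground that “it probably titrates catalyst”.

The simulation gives 1.0 and 2.66, and the doubling factor stands above the forecast.

    substrate + free catalyst ⇌ catalyst intermediate A (K = 720 M⁻¹, k = 2.10 × 10⁵ M⁻¹ s⁻¹)
    reagent + catalyst intermediate A ⇌ catalyst intermediate B (K = 10000 M⁻¹, k = 1.80 × 10⁵ M⁻¹ s⁻¹)
    catalyst intermediate B → released group + catalyst intermediate C (k = 1500 s⁻¹)
    catalyst intermediate C → catalyst intermediate D (k = 35.0 s⁻¹)
    catalyst intermediate D ⇌ free catalyst + product (K = 1.30 × 10⁻⁴ M, k = 37.0 s⁻¹)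
    free catalyst ⇌ dormant form (K = 1.30, k = 0.0370 s⁻¹)
    free catalyst + impurity → spent catalyst (k = 3.30 × 10⁷ M⁻¹ s⁻¹)

In the flask, spent catalyst is 15.0% after 0.500 min, which matches the lost share of 15.0%, and impurity is then 0%. After 5.00 min, the forward step of free catalyst with substrate uses it 770 times faster than the forward step into the off-cycle dormant form. Even so, the flask then holds more dormant form than free catalyst, at 36.7% of the catalyst charge against 28.0%.

The readings come from a simulation for an exercise, and the scatter is random.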